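**Retrosynthetic overview**
1. The quinone ring is not built. It is unveiled last by para-oxidation of the 2'-phenol of an (S)-2'-hydroxyisoflavan, while the fully etherified ring A stays inert.
2. (S)-Isoflavan ⇐ reductive opening of a cis-pterocarpan ⇐ cis-isoflavan-4-ol. C3 is set in a hydride-transfer reduction of the isoflavone with dynamic kinetic resolution.
3. Isoflavone ⇐ flavanone by an oxidative 2→3 aryl shift. The C3–aryl bond is never made by coupling: ring B is first bonded to C2 and then walked over.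
4. Flavanone (ring C, O1–C2 bond) ⇐ 2'-hydroxychalcone by oxa-Michael closure ⇐ Claisen–Schmidt union of an acetophenone (ring A) and a benzaldehyde (ring B).
5. Both halves ⇐ 2,3,4-trimethoxybenzaldehyde. Ring order: C (pyranone), then the transient dihydrofuran of the pterocarpan (opened again), then the quinone by oxidation.

Assumption: the stereocentre in the SMILES reads as (3S), the same spatial sense as (S)-equol, and racemic intermediates are written without stereo labels.

**Route**

Step 1
Reactants: 1 2,3,4-trimethoxybenzaldehyde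
Product: 3 2,3,4-trimethoxyphenol, via 2,3,4-trimethoxyphenyl formate 2 (not isolated)
Conditions: 35% H2O2, cat. H2SO4, MeOH, rt
Reagents that add atoms: hydrogen peroxide, OO
Why: Acid-catalysed Dakin (Baeyer–Villiger-type) oxidation, in which the electron-rich aryl group migrates to oxygen in the perhydrate adduct to give formate 2, which MeOH/H+ cleaves in situ; no stereocentre is involved.

Step 2
Reactants: 3 2,3,4-trimethoxyphenol
Product: 4 1-(2-hydroxy-3,4,5-trimethoxyphenyl)ethan-1-one
Conditions: AcOH, BF3·OEt2 (3 equiv), 90 °C; H2O work-up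
Reagents that add atoms: acetic acid, CC(=O)O
Why: BF3-promoted Friedel–Crafts/Fries ortho-acylation, in which only C6 of the two free positions (ortho to OH, para to the 3-OMe) gives the chelated o-hydroxyaryl ketone as thermodynamic sink, and no OMe ends up ortho to the carbonyl, so none is cleaved.

Step 3
Reactants: 1 2,3,4-trimethoxybenzaldehyde
Product: 5 2-hydroxy-3,4-dimethoxybenzaldehyde
Conditions: BCl3 (1.1 equiv), CH2Cl2, 0 °C → rt; H2O
Reagents that add atoms: none
Why: Chelation-controlled aryl methyl ether cleavage, in which BCl3 bridges the formyl oxygen and the ortho-OMe in a six-membered chelate, so chloride dealkylates only that ether.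

Step 4
Reactants: 5 2-hydroxy-3,4-dimethoxybenzaldehyde
Product: 6 2-(benzyloxy)-3,4-dimethoxybenzaldehyde
Conditions: BnBr, K2CO3, DMF, 60 °C
Reagents that add atoms: benzyl bromide, BrCc1ccccc1
Why: Williamson ether synthesis; the benzyl group shields this phenol from I(III) in step 6 and leaves in the same hydrogenolysis that removes the C4 oxygen in step 7.

Step 5
Reactants: 4 1-(2-hydroxy-3,4,5-trimethoxyphenyl)ethan-1-one; 6 2-(benzyloxy)-3,4-dimethoxybenzaldehyde
Product: 8 (±)-2-[2-(benzyloxy)-3,4-dimethoxyphenyl]-6,7,8-trimethoxychroman-4-one (flavanone), via (E)-3-[2-(benzyloxy)-3,4-dimethoxyphenyl]-1-(2-hydroxy-3,4,5-trimethoxyphenyl)prop-2-en-1-one 7 (not isolated)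
Conditions: KOH (50% aq), EtOH, rt; then AcOH to pH 6, reflux
Reagents that add atoms: none
Why: Claisen–Schmidt condensation gives (E)-chalcone 7, and in the acetate buffer its phenol adds 6-endo to the enone (intramolecular oxa-Michael addition, the chalcone-isomerase step), closing ring C with ring B on C2; the C2 centre is left racemic because step 6 erases it.

Step 6
Reactants: 8 (±)-2-[2-(benzyloxy)-3,4-dimethoxyphenyl]-6,7,8-trimethoxychroman-4-one
Product: 13 (3S,4S)-3-[2-(benzyloxy)-3,4-dimethoxyphenyl]-6,7,8-trimethoxychroman-4-ol (cis-isoflavan-4-ol), via (±)-trans-2-[2-(benzyloxy)-3,4-dimethoxyphenyl]-6,7,8-trimethoxy-3-[phenyl(tosyloxy)-λ3-iodanyl]chroman-4-one 9 (not isolated), via (±)-3-[2-(benzyloxy)-3,4-dimethoxyphenyl]-2-hydroxy-6,7,8-trimethoxychroman-4-one 10 (not isolated), via 3-[2-(benzyloxy)-3,4-dimethoxyphenyl]-6,7,8-trimethoxy-4H-chromen-4-one 11 (not isolated), via (±)-3-[2-(benzyloxy)-3,4-dimethoxyphenyl]-6,7,8-trimethoxychroman-4-one 12 (not isolated)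
Conditions: (i) PhI(OH)OTs (1.05 equiv), MeCN, reflux; (ii) cool, HCO2H–Et3N (5:2), 30 min, then RuCl[(S,S)-TsDPEN](p-cymene) (3 mol %), 40 °C
Reagents that add atoms: none
Why: Proposed new method: a one-flask oxidative 2→3 aryl shift/asymmetric transfer hydrogenation whose halves are known reaction types (hypervalent-iodine 1,2-aryl migration of flavanones to isoflavones; Noyori–Ikariya ATH cascade of isoflavones with dynamic kinetic resolution): the enol of 8 is iodanylated at C3 anti to the aryl group (9), loss of PhI is assisted by the antiperiplanar p-MeO/o-BnO-activated ring through a phenonium ion, the O1-stabilised C2 cation takes up the water released by the reagent (10, the 2-hydroxyisoflavanone of the isoflavone-synthase step) and TsOH dehydrates it to 11, ring A being safe because its oxygen is already tied up in ring C; formate then destroys leftover I(III) and buffers TsOH, Ru–H adds 1,4 to the chromone to give 12, whose C3–H epimerises fast in Et3N, and the (S,S)-catalyst reduces only (3S)-12 on the face that gives the (4S)-carbinol (the same sense as 1-tetralone and chroman-4-one → S), so C3 = S and C4 = S (cis) are set together with PhI and tosylate as spectators.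

Step 7
Reactants: 13 (3S,4S)-3-[2-(benzyloxy)-3,4-dimethoxyphenyl]-6,7,8-trimethoxychroman-4-ol
Product: 16 2,3-dimethoxy-6-[(3S)-6,7,8-trimethoxychroman-3-yl]phenol ((3S)-2'-hydroxy-3',4',6,7,8-pentamethoxyisoflavan), via (3S,4S)-3-(2-hydroxy-3,4-dimethoxyphenyl)-6,7,8-trimethoxychroman-4-ol 14 (not isolated), via (6aS,11aS)-2,3,4,9,10-pentamethoxypterocarpan 15 (not isolated)
Conditions: H2 (1 atm), 10% Pd/C, EtOH, cat. aq HCl, 40 °C
Reagents that add atoms: none
Why: Catalytic hydrogenolysis in which O-debenzylation frees the 2'-OH (14), the electron-rich C4 carbinol ionises and is captured by that OH faster than it can lose H-3 (cis-pterocarpan 15, the pterocarpan-synthase step), and the benzylic C11a–O bond is then cleaved as in the classical pterocarpan → 2'-hydroxyisoflavan reduction; none of these events touches C3, which stays S.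

Step 8
Reactants: 16 2,3-dimethoxy-6-[(3S)-6,7,8-trimethoxychroman-3-yl]phenol
Product: 17 abruquinone B, 2,3-dimethoxy-5-[(3S)-6,7,8-trimethoxychroman-3-yl]cyclohexa-2,5-diene-1,4-dione
Conditions: (KO3S)2NO (2.5 equiv), KH2PO4 buffer (pH 6–7), acetone–H2O, rt
Reagents that add atoms: potassium nitrosodisulfonate (Fremy's salt), [K+].[K+].[O-]S(=O)(=O)N([O])S(=O)(=O)[O-]
Why: Teuber oxidation, in which the nitroxyl radical abstracts the phenolic H and a second equivalent delivers oxygen to the only open position of the phenoxyl radical (C5', para; both ortho positions are blocked), while ring A has no O–H and is inert and the near-neutral buffer leaves C3 (S) untouched.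

**Compound list**
1 | 2,3,4-trimethoxybenzaldehyde | COc1ccc(C=O)c(OC)c1OC | starting material
2 | 2,3,4-trimethoxyphenyl formate | COc1ccc(OC=O)c(OC)c1OC | intermediate
3 | 2,3,4-trimethoxyphenol | COc1ccc(O)c(OC)c1OC | intermediate
4 | 1-(2-hydroxy-3,4,5-trimethoxyphenyl)ethan-1-one | CC(=O)c1cc(OC)c(OC)c(OC)c1O | intermediate
5 | 2-hydroxy-3,4-dimethoxybenzaldehyde | COc1ccc(C=O)c(O)c1OC | intermediate
6 | 2-(benzyloxy)-3,4-dimethoxybenzaldehyde | COc1ccc(C=O)c(OCc2ccccc2)c1OC | intermediate
7 | (E)-3-[2-(benzyloxy)-3,4-dimethoxyphenyl]-1-(2-hydroxy-3,4,5-trimethoxyphenyl)prop-2-en-1-one (2'-hydroxychalcone) | COc1ccc(/C=C/C(=O)c2cc(OC)c(OC)c(OC)c2O)c(OCc2ccccc2)c1OC | intermediate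
8 | (±)-2-[2-(benzyloxy)-3,4-dimethoxyphenyl]-6,7,8-trimethoxychroman-4-one (flavanone, racemic) | COc1ccc(C2CC(=O)c3cc(OC)c(OC)c(OC)c3O2)c(OCc2ccccc2)c1OC | intermediate
9 | (±)-trans-2-[2-(benzyloxy)-3,4-dimethoxyphenyl]-6,7,8-trimethoxy-3-[phenyl(tosyloxy)-λ3-iodanyl]chroman-4-one (racemic) | COc1ccc(C2Oc3c(OC)c(OC)c(OC)cc3C(=O)C2I(OS(=O)(=O)c2ccc(C)cc2)c2ccccc2)c(OCc2ccccc2)c1OC | intermediate
10 | (±)-3-[2-(benzyloxy)-3,4-dimethoxyphenyl]-2-hydroxy-6,7,8-trimethoxychroman-4-one (2-hydroxyisoflavanone, racemic, both diastereomers) | COc1ccc(C2C(O)Oc3c(OC)c(OC)c(OC)cc3C2=O)c(OCc2ccccc2)c1OC | intermediate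
11 | 3-[2-(benzyloxy)-3,4-dimethoxyphenyl]-6,7,8-trimethoxy-4H-chromen-4-one (isoflavone) | COc1ccc(C2=COc3c(OC)c(OC)c(OC)cc3C2=O)c(OCc2ccccc2)c1OC | intermediate
12 | (±)-3-[2-(benzyloxy)-3,4-dimethoxyphenyl]-6,7,8-trimethoxychroman-4-one (isoflavanone, racemising) | COc1ccc(C2COc3c(OC)c(OC)c(OC)cc3C2=O)c(OCc2ccccc2)c1OC | intermediate
13 | (3S,4S)-3-[2-(benzyloxy)-3,4-dimethoxyphenyl]-6,7,8-trimethoxychroman-4-ol (cis) | COc1ccc([C@H]2COc3c(cc(OC)c(OC)c3OC)[C@H]2O)c(OCc2ccccc2)c1OC | intermediate
14 | (3S,4S)-3-(2-hydroxy-3,4-dimethoxyphenyl)-6,7,8-trimethoxychroman-4-ol (cis) | COc1ccc([C@H]2COc3c(cc(OC)c(OC)c3OC)[C@H]2O)c(O)c1OC | intermediate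
15 | (6aS,11aS)-2,3,4,9,10-pentamethoxy-6a,11a-dihydro-6H-[1]benzofuro[3,2-c]chromene (cis-pterocarpan) | COc1ccc2[C@H]3COc4c(cc(OC)c(OC)c4OC)[C@H]3Oc2c1OC | intermediate
16 | 2,3-dimethoxy-6-[(3S)-6,7,8-trimethoxychroman-3-yl]phenol | COc1ccc([C@H]2COc3c(cc(OC)c(OC)c3OC)C2)c(O)c1OC | intermediate
17 | abruquinone B, 2,3-dimethoxy-5-[(3S)-6,7,8-trimethoxychroman-3-yl]cyclohexa-2,5-diene-1,4-dione | COC1=C(OC)C(=O)C([C@H]2COc3c(cc(OC)c(OC)c3OC)C2)=CC1=O | target

**Step count**
Total step count: 8.
Longest linear sequence: 6 (steps 1, 2, 5, 6, 7, 8; 1 → 3 → 4 → 8 → 13 → 16 → 17).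

**Steps most likely to fail**

Step 6 is most at risk. Plain dehydrogenation to the flavone, C3 tosyloxylation, or attack of I(III) on the trialkoxy ring B can compete with the aryl shift. The crude oxidation mixture may also slow the Ru catalyst. The fallback moves the aryl shift in front of ring closure and gives up the one-flask format.
- It sets out from chalcone 7, isolated by stopping step 5 after the aldol stage (cold dilute HCl, filtration).
- Tl(NO3)3·3H2O in MeOH–HC(OMe)3 at room temperature effects oxythallation and 1,2-aryl shift on the open chain. This gives the keto acetal 2-[2-(benzyloxy)-3,4-dimethoxyphenyl]-1-(2-hydroxy-3,4,5-trimethoxyphenyl)-3,3-dimethoxypropan-1-one F1.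
- Warm 10% HCl in MeOH closes the pyranone by attack of the phenol on the acetal carbon.
- The fallback comes back to the route at isoflavone 11, now isolated and recrystallised before it meets the Ru catalyst under the stage (ii) conditions.

Step 7 is second. If the C4 cation loses H-3, the resulting isoflav-3-ene is hydrogenated without selectivity and the ee erodes. The pterocarpan C–O bond may also resist 1 atm of H2. The fallback removes the C4 oxygen through a radical, so no cation is formed.
- It sets out from 13.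
- NaH, CS2 and MeI in THF give the xanthate O-{(3S,4S)-3-[2-(benzyloxy)-3,4-dimethoxyphenyl]-6,7,8-trimethoxychroman-4-yl} S-methyl carbonodithioate F2. Thermal syn-elimination is blocked because H-3 is anti to the xanthate.
- Bu3SnH/AIBN in toluene at 80 °C (Barton–McCombie deoxygenation) gives (3S)-3-[2-(benzyloxy)-3,4-dimethoxyphenyl]-6,7,8-trimethoxychroman F3.
- Neutral hydrogenolysis (H2, Pd/C, EtOAc) frees the phenol, and the fallback comes back at 16.

Step 5 is third. The electron-rich, ortho-substituted ring B shifts the chalcone/flavanone equilibrium toward 7. The fallback replaces the reversible oxa-Michael addition by an irreversible SN2 ring closure.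
- It sets out from 4 and 6.
- The dianion of 4 (LDA, 2.2 equiv, THF, −78 °C) adds to 6 to give the β-hydroxy ketone 3-[2-(benzyloxy)-3,4-dimethoxyphenyl]-3-hydroxy-1-(2-hydroxy-3,4,5-trimethoxyphenyl)propan-1-one F4.
- PPh3/DIAD (Mitsunobu reaction) lets the phenol displace the activated benzylic oxygen, and the fallback comes back at 8.

**Further compounds**
F1 | step 6 | 2-[2-(benzyloxy)-3,4-dimethoxyphenyl]-1-(2-hydroxy-3,4,5-trimethoxyphenyl)-3,3-dimethoxypropan-1-one (racemic) | COc1ccc(C(C(OC)OC)C(=O)c2cc(OC)c(OC)c(OC)c2O)c(OCc2ccccc2)c1OC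
F2 | step 7 | O-{(3S,4S)-3-[2-(benzyloxy)-3,4-dimethoxyphenyl]-6,7,8-trimethoxychroman-4-yl} S-methyl carbonodithioate | COc1ccc([C@H]2COc3c(cc(OC)c(OC)c3OC)[C@H]2OC(=S)SC)c(OCc2ccccc2)c1OC
F3 | step 7 | (3S)-3-[2-(benzyloxy)-3,4-dimethoxyphenyl]-6,7,8-trimethoxychroman | COc1ccc([C@H]2COc3c(cc(OC)c(OC)c3OC)C2)c(OCc2ccccc2)c1OC
F4 | step 5 | 3-[2-(benzyloxy)-3,4-dimethoxyphenyl]-3-hydroxy-1-(2-hydroxy-3,4,5-trimethoxyphenyl)propan-1-one (racemic) | COc1ccc(C(O)CC(=O)c2cc(OC)c(OC)c(OC)c2O)c(OCc2ccccc2)c1OC
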